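Which of these flasks ends with the most target, and how much do the first and last hold?

the same everywhere: starting material 0.10 M
- spring: reagent 0.50 M (in portions, 2); initiator 1.7 mM; run made earlier; portions every 1.0 min
- dawn: reagent 0.50 M (in portions, 2); initiator 33 mM; run made earlier; portions every 1.0 min
- delta: reagent 0.500 M (in portions, 2); initiator 2.0 mM; the portions of reagent follow each other after 1.0 min, the first at the start; time 12 min
- zeta: reagent 0.500 M (in portions, 2); initiator 1.5 mM; the portions of reagent follow each other after 1.0 min, the first at the start; time 12 min
- alpha: reagent 0.500 M (in portions, 2); initiator 25 mM; the portions of reagent follow each other after 1.0 min, the first at the start; time 12 min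
- epsilon: reagent 0.500 M (in portions, 2); initiator 12 mM; the portions of reagent follow each other after 1.0 min, the first at the start; time 12 min
- gamma: reagent 0.500 M (in portions, 2); initiator 5.9 mM; the portions of reagent follow each other after 1.0 min, the first at the start; time 12 min

- spring (time / min: target / %, starting material / %): 0.500: 7, 93; 0.833: 7, 93; 1.50: 15, 83; 3.00: 29, 72; 6.00: 44, 58
- dawn (time / min: target / %, starting material / %): 0.500: 21, 77; 1.50: 50, 47; 3.00: 74, 20; 4.00: 83, 18; 6.00: 90, 9

(scatter of a reading: 1.5 percentage points)

- ranking by amount of target, in percent of the starting material charged, from high to low, at 12 min (delta / zeta / alpha / epsilon / gamma)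
- the amount of target, in percent of the starting material charged of the flask you put first, at 12 min
- the amount of target, in percent of the starting material charged of the flask you put last, at 12 min

- percentages count the starting material that a species holds: one ended chains B counts as two
- candidate steps: initiator -> 2 initiating radical; starting material + initiating radical <-> chain carrier; reagent + chain carrier -> target + initiating radical; 2 initiating radical -> ended chains A; 2 chain carrier -> ended chains B; 2 reagent -> self-condensation product

The flasks differ in initiator, so I need how target depends on it. Let L be the log-conversion, the natural logarithm of the starting material charged over the part not turned into target. If the loss is pseudo-first-order under a radical level going as the root of the initiator charge c, the rate integrates in closed form to L = √c · f(t), with f shared by flasks of this recipe. As a reading, dawn's L over spring's is 3.93 at 3.00 min and 3.97 at 6.00 min, against a root ratio of 4.41, and with a scatter of 1.5 percentage points on each reading I take the root as a working rule.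

I carry Λ, the log-conversion at the asked time of a flask holding spring's initiator. Scaling dawn down by the root ratio and averaging with spring gives 0.324 at 3.00 min and 0.551 at 6.00 min. L cannot fall, so from these readings Λ is at least 0.551. The window from 3.00 min to 6.00 min gains 0.701 of what the window up to 3.00 min gains, so as a reading the slope is falling, and holding it at its later value caps my estimate of Λ at 1.01. If the initiator decays first-order, each window of that length gains that same fraction of the one before, which tightens my estimate of Λ to 0.822.

L rises with c, so the ranking follows the initiator charge, with alpha highest and zeta lowest. On this reckoning alpha lies between 87.9 % and 97.9 %, and my value is 95.7 %. On the same reckoning zeta lies between 40.4 % and 61.1 %, and my value is 53.8 %.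

The forecast, reading “a radical chain”, gives alpha > epsilon > gamma > delta > zeta, with 95 % and 59 %, both inside these brackets, though its low stands 5.2 points above my value.

The flasks give alpha > epsilon > gamma > delta > zeta, with 96.0 % and 56.7 %, also inside the brackets.

    initiator → 2 initiating radical (k = 0.00280 s⁻¹)
    starting material + initiating radical ⇌ chain carrier (K = 6.70 × 10⁵ L mol⁻¹, k = 16000 L mol⁻¹ s⁻¹)
    reagent + chain carrier → target + initiating radical (k = 5200 L mol⁻¹ s⁻¹)
    2 initiating radical → ended chains A (k = 2.90 × 10⁸ L mol⁻¹ s⁻¹)
    2 chain carrier → ended chains B (k = 2.90 × 10⁷ L mol⁻¹ s⁻¹)
    2 reagent → self-condensation product (k = 0.00370 L mol⁻¹ s⁻¹)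

In zeta the initiator falls with a half-life of 4.1 min to 13.3 % of its charge at 12.0 min, and during that fall the step from reagent and chain carrier to target has, by 6.00 min, 72 % of its turnover up to 12.0 min behind it. At 12.0 min zeta still holds starting material at 43.1 % and reagent at 25.1 % of its charge. Zeta's 56.7 % makes Λ 0.890, more than my 0.822. Carried to the neighbour of zeta with 3.70 mM of initiator, that Λ gives 73.1 %, and that flask holds 73.4 %.

(The numbers in the tables were computed with made-up constants, and the scatter is random.)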